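At late times beta stands still: its target reads 60.5% at 1.50 min and 60.4% at 4.00 min, a change inside the scatter of 1 percentage point.

| flask | substrate | reagent | capture agent | free catalyst | second catalyst | remark | time |
|---|---|---|---|---|---|---|---|
| gamma | 2 mM | 3.6 mM | 2 mM | 40 µM | 9.5 µM | run made earlier |  |
| alpha | 2 mM | 3.6 mM | 2 mM | 40 µM | 15 µM | run made earlier |  |
| beta | 2 mM | 3.6 mM | 2 mM | 60 µM | 6.8 µM | run made earlier |  |
| flask | 2.0 mM | 3.60 mM | 2.00 mM | 40 µM | 6.8 µM |  | 5.0 min |

| run | time / min | target / % | trapped intermediate / % | substrate / % |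
|---|---|---|---|---|
| gamma | 0.333 | 60.6 | 23.0 | 0.5 |
| gamma | 0.667 | 59.8 | 24.7 | 0 |
| gamma | 1.50 | 62.0 | 26.6 | 0.1 |
| gamma | 4.00 | 60.8 | 23.3 | 0 |
| alpha | 0.500 | 70.5 | 17.7 | 0 |
| alpha | 1.33 | 68.0 | 19.4 | 0.5 |
| alpha | 2.50 | 66.0 | 18.3 | 0 |
| alpha | 4.00 | 69.5 | 16.9 | 0.1 |
| beta | 0.333 | 56.9 | 28.3 | 0.5 |
| beta | 0.667 | 59.3 | 31.2 | 0.6 |
| beta | 1.50 | 60.5 | 31.4 | 0 |
| beta | 4.00 | 60.4 | 31.4 | 0 |

(scatter of a reading: 1 percentage point)

- ratio of target to trapped intermediate at 2.0 s
- ratio of target to trapped intermediate at 20 s
- ratio of target to trapped intermediate at 5.0 min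
- which of target and trapped intermediate there is more of at 5.0 min

The ladder of times starts with substrate, which in gamma already reads 0.5% at 0.333 min. The next rung belongs to the products, which go on after substrate: in beta, with substrate at 0.5% at 0.333 min, target reads 56.9% there and 60.5% at 1.50 min, while trapped intermediate goes from 28.3% to 31.4%. Their ratio in beta reads 2.01 and then 1.93, a difference the scatter can account for. The last rung is the flat stretch beta shows from 1.50 min to 4.00 min, and 2.0 s stands before any reading, unobserved.

My own reckoning takes both products as branches of one short-lived precursor, with the target branch going with reagent and second catalyst and the trapped branch with capture agent. If b and u are the fractions of reagent and capture agent left, ln b / ln u stays constant during conversion and equals κ = S·c, where c is the second catalyst and S is a selectivity factor per unit of second catalyst. In this reckoning the starting ratio of target to trapped intermediate is κ times reagent over capture agent, so reagent and capture agent enter it as second catalyst does.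

The mean readings give S = 0.160 µM⁻¹ in alpha, 0.155 µM⁻¹ in gamma and 0.161 µM⁻¹ in beta, with mean 0.159 µM⁻¹.

For the flask, κ = 1.08, so its starting ratio is κ times reagent over capture agent, 1.94. Taking gamma's 85.2% for the two products together leaves u near 71.0%, and the final ratio is 1.92.

The forecast gives 1.9, 1.95 and 1.9, with target ahead, holding that “the product ratio is set by then and does not evolve”.

The flask gives 1.90 at 2.0 s, 1.89 at 20 s and 1.89 at 5.0 min, with target at 56.5% against 30.0% of trapped intermediate. It ends with 69% of its reagent and 70% of its capture agent, which puts S at 0.155 µM⁻¹ for this flask.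

    reagent + second catalyst + open intermediate → second catalyst + target (k = 5.66 × 10⁶ M⁻² s⁻¹)
    open intermediate + capture agent → trapped intermediate (k = 36.4 M⁻¹ s⁻¹)
    substrate + free catalyst → free catalyst + open intermediate (k = 15000 M⁻¹ s⁻¹)
    2 substrate → self-condensation product (k = 49.3 M⁻¹ s⁻¹)

For a neighbour flask with 0.012 mM of second catalyst, S gives κ = 1.90 and a starting ratio of 3.43. The flask's product total then puts u near 80.5% and the final ratio at 3.12. The computed ratio for that neighbour is 3.04, with 79% of its capture agent left.

All runs are simulated on assumed constants, noise included.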